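**Retrosynthetic overview**

1. Target 33 ⇐ Δ6-alkene lactone 31 (epoxidation, then Cp2TiCl opening to the 6-hydroxy-7(19)-ene). The lactone ring is closed last, from C16-OH and C3-OH (hydroboration, oxidative lactonisation).
2. 31 ⇐ tricycle 22. The C11 carbinol comes from MeMgBr on the ketone unmasked from an enol ether. 22 ⇐ intramolecular Diels–Alder of oxonene 21 (2-methoxydiene on C9, enone on C2), which forms the cyclohexene and oxolane rings and sets C1, C10 and C14 in one step.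
3. Oxonene 12 ⇐ ring-closing metathesis of acyclic ether 11. The C3 carbinol follows by MeMgCl addition to the ring ketone.
4. Ether stereocentre C9 ⇐ alkylation of dioxanone 9 (a glycolate locked onto the C2/C3 diol). C2 ⇐ Felkin addition of 2-lithio-1,3-dithiane (masked C1 aldehyde) to aldehyde 4.
5. C4 (and the relay centre C3) ⇐ 2-deoxy-L-ribose. Ring order: oxonene → cyclohexene + oxolane (cycloaddition) → lactone.

Assumption: 2-deoxy-L-ribose and dimethyl (1-diazo-2-oxopropyl)phosphonate are bought; C-numbers in descriptive names are briarellin locants, and "oxonene" means the ring O–C2–C3–C4–C5–C6=C7–C8–C9.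

**Route**

Step 1
Reactants: 1 2-deoxy-L-ribose
Product: 2 2-deoxy-3,4-O-isopropylidene-L-erythro-pentopyranose
Conditions: 2-methoxypropene, PPTS (cat.), DMF, 0 °C
Reagents that add atoms: 2-methoxypropene, COC(C)=C
Why: Kinetic acetonide formation on the cis-3,4-diol of the pyranose leaves only the lactol OH free and touches no stereocentre.

Step 2
Reactants: 2 2-deoxy-3,4-O-isopropylidene-L-erythro-pentopyranose
Product: 3 [(4S,5R)-2,2-dimethyl-5-(prop-2-en-1-yl)-1,3-dioxolan-4-yl]methanol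
Conditions: Ph3PCH3Br, KOtBu, THF, 0 °C → rt
Reagents that add atoms: methyltriphenylphosphonium bromide, C[P+](c1ccccc1)(c1ccccc1)c1ccccc1.[Br-]
Why: Wittig methylenation of the open-chain aldehyde form of the lactol gives the terminal alkene (future C5–C6) and frees the primary alcohol.

Step 3
Reactants: 3 [(4S,5R)-2,2-dimethyl-5-(prop-2-en-1-yl)-1,3-dioxolan-4-yl]methanol
Product: 4 (4R,5R)-2,2-dimethyl-5-(prop-2-en-1-yl)-1,3-dioxolane-4-carbaldehyde
Conditions: Dess–Martin periodinane, CH2Cl2, 0 °C → rt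
Reagents that add atoms: none
Why: Dess–Martin oxidation gives the α-alkoxy aldehyde under neutral conditions without epimerisation.

Step 4
Reactants: 4 (4R,5R)-2,2-dimethyl-5-(prop-2-en-1-yl)-1,3-dioxolane-4-carbaldehyde
Product: 5 (R)-(1,3-dithian-2-yl)[(4S,5R)-2,2-dimethyl-5-(prop-2-en-1-yl)-1,3-dioxolan-4-yl]methanol
Conditions: 1,3-dithiane, n-BuLi, THF, −30 °C; then 4, −78 °C
Reagents that add atoms: 1,3-dithiane, C1CSCSC1
Why: Corey–Seebach addition of the acyl-anion equivalent proceeds in the Felkin–Anh sense (anti to the dioxolane C–O bond), so the ribose-derived C3 sets C2 as the 2,3-anti carbinol and C1 arrives as a masked aldehyde.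

Step 5
Reactants: 5 (R)-(1,3-dithian-2-yl)[(4S,5R)-2,2-dimethyl-5-(prop-2-en-1-yl)-1,3-dioxolan-4-yl]methanol
Product: 8 (5R,6R)-5-(1,3-dithian-2-yl)-6-[(1R)-1-hydroxybut-3-en-1-yl]-1,4-dioxan-2-one, via carboxymethyl ether 6 (not isolated), via dihydroxy acid 7 (not isolated)
Conditions: NaH, BrCH2CO2H, THF/DMF, 0 °C → rt; 80% aq AcOH, 50 °C; PPTS (cat.), toluene, reflux
Reagents that add atoms: bromoacetic acid, OC(=O)CBr
Why: Williamson etherification of the only free hydroxyl, acetonide hydrolysis and six-ring (rather than seven-ring) lactonisation onto O3 give the glycolate dioxanone with the C2 and C3 substituents cis.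

Step 6
Reactants: 8 (5R,6R)-5-(1,3-dithian-2-yl)-6-[(1R)-1-hydroxybut-3-en-1-yl]-1,4-dioxan-2-one
Product: 9 (5R,6S)-6-[(1R)-1-{[tert-butyl(dimethyl)silyl]oxy}but-3-en-1-yl]-5-(1,3-dithian-2-yl)-1,4-dioxan-2-one
Conditions: TBSOTf, 2,6-lutidine, CH2Cl2, −78 → 0 °C
Reagents that add atoms: tert-butyldimethylsilyl triflate, CC(C)(C)[Si](C)(C)OS(=O)(=O)C(F)(F)F
Why: Silylation protects the C4 hydroxyl as a bulky, non-chelating ether for the enolate, hydride and Grignard steps ahead.

Step 7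
Reactants: 9 (5R,6S)-6-[(1R)-1-{[tert-butyl(dimethyl)silyl]oxy}but-3-en-1-yl]-5-(1,3-dithian-2-yl)-1,4-dioxan-2-one
Product: 10 (3S,5R,6S)-6-[(1R)-1-{[tert-butyl(dimethyl)silyl]oxy}but-3-en-1-yl]-5-(1,3-dithian-2-yl)-3-(2-methylprop-2-en-1-yl)-1,4-dioxan-2-one
Conditions: LiN(iPr)2, THF, −78 °C; CH2=C(CH3)CH2Br, DMPU, −78 → −40 °C
Reagents that add atoms: 3-bromo-2-methylprop-1-ene, C=C(C)CBr
Why: In this substrate-controlled glycolate enolate alkylation the electrophile enters anti to the two cis ring substituents, which sets C9 trans to the C2 substituent.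

Step 8
Reactants: 10 (3S,5R,6S)-6-[(1R)-1-{[tert-butyl(dimethyl)silyl]oxy}but-3-en-1-yl]-5-(1,3-dithian-2-yl)-3-(2-methylprop-2-en-1-yl)-1,4-dioxan-2-one
Product: 11 (2S)-2-{[(1R,2S,3R)-3-{[tert-butyl(dimethyl)silyl]oxy}-1-(1,3-dithian-2-yl)-2-hydroxyhex-5-en-1-yl]oxy}-4-methylpent-4-en-1-ol
Conditions: LiAlH4, THF, 0 °C
Reagents that add atoms: none
Why: Hydride reduction opens the lactone to the C10 primary and C3 secondary alcohols, releasing the acyclic bis-alkenyl ether.

Step 9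
Reactants: 11 (2S)-2-{[(1R,2S,3R)-3-{[tert-butyl(dimethyl)silyl]oxy}-1-(1,3-dithian-2-yl)-2-hydroxyhex-5-en-1-yl]oxy}-4-methylpent-4-en-1-ol
Product: 12 oxonene diol
Conditions: second-generation Grubbs catalyst (5 mol %), CH2Cl2 (2 mM), 40 °C
Reagents that add atoms: none
Why: Ring-closing metathesis of the allyl and methallyl groups, helped by the gauche-disposed C–O bonds of the ether chain, closes the nine-membered ring, whose size enforces the (Z)-C6=C7 alkene.

Step 10
Reactants: 12 oxonene diol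
Product: 13 oxonene keto aldehyde
Conditions: (COCl)2, DMSO, CH2Cl2, −78 °C; Et3N, −78 → −20 °C
Reagents that add atoms: none
Why: Swern oxidation converts both alcohols (C10 to the aldehyde, C3 to the ketone) and leaves the thioacetal intact.

Step 11
Reactants: 14 dimethyl (1-diazo-2-oxopropyl)phosphonate
Product: 15 dimethyl (1-methoxy-2-oxopropyl)phosphonate
Conditions: MeOH, Rh2(OAc)4 (1 mol %), CH2Cl2, rt
Reagents that add atoms: methanol, CO
Why: Rhodium carbenoid O–H insertion into methanol gives the α-methoxy β-ketophosphonate needed to bring in C11 with its oxygen.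

Step 12
Reactants: 13 oxonene keto aldehyde; 15 dimethyl (1-methoxy-2-oxopropyl)phosphonate
Product: 16 oxonene methoxy enone
Conditions: LiCl, DBU, MeCN, 0 °C → rt
Reagents that add atoms: none
Why: Masamune–Roush Horner–Wadsworth–Emmons olefination reacts only at the aldehyde and places the acyl group trans to C9, giving the (Z)-enol ether.

Step 13
Reactants: 16 oxonene methoxy enone
Product: 17 oxonene dienyl triflate
Conditions: KN(SiMe3)2, THF, −78 °C; PhNTf2
Reagents that add atoms: N-phenylbis(trifluoromethanesulfonimide), O=S(=O)(N(c1ccccc1)S(=O)(=O)C(F)(F)F)C(F)(F)F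
Why: Kinetic deprotonation of the unhindered methyl ketone (faster than the hindered C2 and C4 methines) and O-triflation give the 2-methoxy-3-triflyloxy diene.

Step 14
Reactants: 17 oxonene dienyl triflate
Product: 18 oxonene methoxydiene ketone
Conditions: Pd(OAc)2 (5 mol %), PPh3, Bu3N, HCO2H, DMF, 60 °C
Reagents that add atoms: none
Why: Palladium-catalysed formate reduction of the enol triflate (Cacchi conditions) replaces OTf by H and gives the (Z)-2-methoxy-1,3-diene.

Step 15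
Reactants: 18 oxonene methoxydiene ketone
Product: 19 oxonene tertiary carbinol
Conditions: MeMgCl, THF, −78 °C
Reagents that add atoms: methylmagnesium chloride, C[Mg]Cl
Why: Grignard addition to the ring ketone from the peripheral face, in the Felkin sense to both flanking C–O stereocentres (the C4 silyl ether does not chelate), sets C3 with its oxygen trans to O4.

Step 16
Reactants: 19 oxonene tertiary carbinol
Product: 20 oxonene C1 aldehyde
Conditions: MeI, CaCO3, MeCN/H2O (9:1), 40 °C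
Reagents that add atoms: water, O
Why: Alkylative thioacetal hydrolysis (S-methylation, then water) under carbonate buffering frees the C1 aldehyde without acid and so spares the enol-ether diene.

Step 17
Reactants: 20 oxonene C1 aldehyde
Product: 22 Diels–Alder tricycle, via enone triene 21 (not isolated)
Conditions: Ph3P=CHC(O)CH3, CH2Cl2, rt → 40 °C
Reagents that add atoms: 1-(triphenylphosphoranylidene)propan-2-one, CC(=O)C=P(c1ccccc1)(c1ccccc1)c1ccccc1
Why: Wittig olefination gives the (E)-enone, which undergoes spontaneous intramolecular Diels–Alder cycloaddition through the exo transition state imposed by the oxonene tether, forming the cyclohexene and oxolane rings and setting C1, C10 (cis fusion, anti to H2/H9) and C14 (acyl trans to C2).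

Step 18
Reactants: 22 Diels–Alder tricycle
Product: 24 C11 ketone, via isopropenyl enol ether 23 (not isolated)
Conditions: Ph3PCH3Br, KOtBu, THF, 0 °C; then oxalic acid, THF/H2O, 0 °C
Reagents that add atoms: methyltriphenylphosphonium bromide, C[P+](c1ccccc1)(c1ccccc1)c1ccccc1.[Br-]; water, O
Why: Wittig methylenation of the C15 ketone (C11 still masked) installs C16, and mild acid hydrolysis of the enol ether then unveils the C11 ketone.

Step 19
Reactants: 24 C11 ketone
Product: 25 C11 tertiary carbinol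
Conditions: MeMgBr, THF, −78 °C
Reagents that add atoms: methylmagnesium bromide, C[Mg]Br
Why: Grignard addition from the convex face, anti to the axial C10–C9 bond of the cis-fused bicycle, places the methyl axial and the hydroxyl cis to C9, as in the target.

Step 20
Reactants: 25 C11 tertiary carbinol
Product: 26 C4 alcohol
Conditions: Bu4NF, THF, 0 °C → rt
Reagents that add atoms: none
Why: Fluoride desilylation frees the only secondary hydroxyl of the molecule.

Step 21
Reactants: 26 C4 alcohol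
Product: 27 C4 octanoate
Conditions: C7H15COCl, pyridine, DMAP (cat.), CH2Cl2, 0 °C
Reagents that add atoms: octanoyl chloride, CCCCCCCC(=O)Cl
Why: DMAP-catalysed acylation is selective for the secondary alcohol over the two tertiary ones.

Step 22
Reactants: 27 C4 octanoate
Product: 29 C16 primary alcohol, via alkylborane 28 (not isolated)
Conditions: 9-BBN, THF, 0 °C → rt; NaBO3·4H2O, H2O
Reagents that add atoms: sodium perborate, [Na+].[O-]OB=O
Why: Hydroboration–oxidation with the bulky borane picks the 1,1-disubstituted alkene over the ring alkene and adds anti to C1 on the conformer with H14 eclipsing the alkene, which sets C15 as R.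

Step 23
Reactants: 29 C16 primary alcohol
Product: 31 seven-ring lactone, via hydroxy aldehyde 30 (not isolated)
Conditions: TEMPO (cat.), PhI(OAc)2, CH2Cl2, rt
Reagents that add atoms: none
Why: Oxidative lactonisation (aldehyde, lactol with the nearby C3 hydroxyl, then lactone) closes the oxepanone; the C11 hydroxyl is trans-disposed to C15 and cannot take part.

Step 24
Reactants: 31 seven-ring lactone
Product: 32 6,7-epoxide
Conditions: mCPBA, CH2Cl2, 0 °C
Reagents that add atoms: 3-chloroperbenzoic acid, OOC(=O)c1cccc(Cl)c1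
Why: Prilezhaev epoxidation of the only remaining alkene from the exposed outer face of the bridged oxonene sets the C6–O bond (the C3 oxygen is tied up in the lactone, so no transannular ether can form).

Step 25
Reactants: 32 6,7-epoxide
Product: 33 target
Conditions: Cp2TiCl2, Mn, THF, rt; then aq. HCl
Reagents that add atoms: none
Why: Homolytic epoxide opening by Cp2TiCl (Nugent–RajanBabu) gives the tertiary C7 radical with C6–O intact, and trapping followed by β-hydride loss from the methyl group delivers the exocyclic allylic alcohol with C6 unchanged.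

**Compound list**

1 | 2-deoxy-L-ribose, (3R,4S)-3,4,5-trihydroxypentanal (drawn open-chain) | O=CC[C@@H](O)[C@@H](O)CO | starting material
2 | 2-deoxy-3,4-O-isopropylidene-L-erythro-pentopyranose (anomer mixture) | OC1C[C@H]2OC(C)(C)O[C@H]2CO1 | intermediate
3 | [(4S,5R)-2,2-dimethyl-5-(prop-2-en-1-yl)-1,3-dioxolan-4-yl]methanol | C=CC[C@H]1OC(C)(C)O[C@H]1CO | intermediate
4 | (4R,5R)-2,2-dimethyl-5-(prop-2-en-1-yl)-1,3-dioxolane-4-carbaldehyde | C=CC[C@H]1OC(C)(C)O[C@H]1C=O | intermediate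
5 | (R)-(1,3-dithian-2-yl)[(4S,5R)-2,2-dimethyl-5-(prop-2-en-1-yl)-1,3-dioxolan-4-yl]methanol | C=CC[C@H]1OC(C)(C)O[C@H]1[C@@H](O)C2SCCCS2 | intermediate
6 | carboxymethyl ether: 5 with the carbinol oxygen carrying CH2CO2H, acetonide intact | C=CC[C@H]1OC(C)(C)O[C@H]1[C@@H](OCC(=O)O)C2SCCCS2 | intermediate
7 | dihydroxy acid: 2-{[(1R,2R,3R)-1-(1,3-dithian-2-yl)-2,3-dihydroxyhex-5-en-1-yl]oxy}acetic acid | C=CC[C@@H](O)[C@@H](O)[C@@H](OCC(=O)O)C1SCCCS1 | intermediate
8 | (5R,6R)-5-(1,3-dithian-2-yl)-6-[(1R)-1-hydroxybut-3-en-1-yl]-1,4-dioxan-2-one | C=CC[C@@H](O)[C@H]1OC(=O)CO[C@H]1C2SCCCS2 | intermediate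
9 | (5R,6S)-6-[(1R)-1-{[tert-butyl(dimethyl)silyl]oxy}but-3-en-1-yl]-5-(1,3-dithian-2-yl)-1,4-dioxan-2-one | C=CC[C@@H](O[Si](C)(C)C(C)(C)C)[C@H]1OC(=O)CO[C@H]1C2SCCCS2 | intermediate
10 | (3S,5R,6S)-6-[(1R)-1-{[tert-butyl(dimethyl)silyl]oxy}but-3-en-1-yl]-5-(1,3-dithian-2-yl)-3-(2-methylprop-2-en-1-yl)-1,4-dioxan-2-one | C=CC[C@@H](O[Si](C)(C)C(C)(C)C)[C@H]1OC(=O)[C@H](CC(C)=C)O[C@H]1C2SCCCS2 | intermediate
11 | (2S)-2-{[(1R,2S,3R)-3-{[tert-butyl(dimethyl)silyl]oxy}-1-(1,3-dithian-2-yl)-2-hydroxyhex-5-en-1-yl]oxy}-4-methylpent-4-en-1-ol | C=CC[C@@H](O[Si](C)(C)C(C)(C)C)[C@@H](O)[C@@H](O[C@H](CO)CC(C)=C)C1SCCCS1 | intermediate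
12 | oxonene diol: (6Z)-oxonene with C2 1,3-dithian-2-yl, C3 OH, C4 OTBS, C7 CH3, C9 CH2OH; 2R,3S,4R,9S; H2 and H9 cis | OC[C@@H]1C/C(C)=C\C[C@@H](O[Si](C)(C)C(C)(C)C)[C@@H](O)[C@@H](O1)C2SCCCS2 | intermediate
13 | oxonene keto aldehyde: 12 with C3 ketone and C9 CHO; 2R,4R,9S | O=C[C@@H]1C/C(C)=C\C[C@@H](O[Si](C)(C)C(C)(C)C)C(=O)[C@@H](O1)C2SCCCS2 | intermediate
14 | dimethyl (1-diazo-2-oxopropyl)phosphonate | CC(=O)C(=[N+]=[N-])P(=O)(OC)OC | starting material
15 | dimethyl (1-methoxy-2-oxopropyl)phosphonate (racemic) | COC(C(C)=O)P(=O)(OC)OC | intermediate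
16 | oxonene methoxy enone: 13 with C9 carrying (Z)-CH=C(OCH3)–C(O)CH3 (C10=C11, C9 cis to OCH3) | CC(=O)/C(OC)=C/[C@@H]1C/C(C)=C\C[C@@H](O[Si](C)(C)C(C)(C)C)C(=O)[C@@H](O1)C2SCCCS2 | intermediate
17 | oxonene dienyl triflate: 16 with C12 as C(OSO2CF3)=CH2 | C=C(OS(=O)(=O)C(F)(F)F)/C(OC)=C/[C@@H]1C/C(C)=C\C[C@@H](O[Si](C)(C)C(C)(C)C)C(=O)[C@@H](O1)C2SCCCS2 | intermediate
18 | oxonene methoxydiene ketone: C9 carries (1Z)-2-methoxybuta-1,3-dien-1-yl, C3 ketone | C=C/C(OC)=C/[C@@H]1C/C(C)=C\C[C@@H](O[Si](C)(C)C(C)(C)C)C(=O)[C@@H](O1)C2SCCCS2 | intermediate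
19 | oxonene tertiary carbinol: 18 with C3 as C(CH3)OH, hydroxyl trans to O4 | C=C/C(OC)=C/[C@@H]1C/C(C)=C\C[C@@H](O[Si](C)(C)C(C)(C)C)[C@](C)(O)[C@@H](O1)C2SCCCS2 | intermediate
20 | oxonene C1 aldehyde: 19 with CHO on C2 in place of the dithiane | C=C/C(OC)=C/[C@@H]1C/C(C)=C\C[C@@H](O[Si](C)(C)C(C)(C)C)[C@](C)(O)[C@@H](O1)C=O | intermediate
21 | enone triene: 20 with C2 carrying (E)-CH=CH–C(O)CH3 | C=C/C(OC)=C/[C@@H]1C/C(C)=C\C[C@@H](O[Si](C)(C)C(C)(C)C)[C@](C)(O)[C@@H](O1)/C=C/C(C)=O | intermediate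
22 | Diels–Alder tricycle: oxolane (O, C2, C1, C10, C9) cis-fused to cyclohexene (C11(OCH3)=C12) and bridged by the (6Z)-oxonene; C14 acetyl trans to C2; C3 CH3/OH; C4 OTBS; H1/H10 cis and anti to H2/H9 | C/C1=C/C[C@@H](O[Si](C)(C)C(C)(C)C)[C@](C)(O)[C@H]2O[C@@H](C1)[C@@H]1C(OC)=CC[C@@H](C(C)=O)[C@@H]12 | intermediate
23 | isopropenyl enol ether: 22 with C14 prop-1-en-2-yl | C/C1=C/C[C@@H](O[Si](C)(C)C(C)(C)C)[C@](C)(O)[C@H]2O[C@@H](C1)[C@@H]1C(OC)=CC[C@@H](C(C)=C)[C@@H]12 | intermediate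
24 | C11 ketone: 23 with C11=O, C12 CH2 | C/C1=C/C[C@@H](O[Si](C)(C)C(C)(C)C)[C@](C)(O)[C@H]2O[C@@H](C1)[C@@H]1C(=O)CC[C@@H](C(C)=C)[C@@H]12 | intermediate
25 | C11 tertiary carbinol: 24 with C11 C(CH3)OH, hydroxyl cis to C9 | C/C1=C/C[C@@H](O[Si](C)(C)C(C)(C)C)[C@](C)(O)[C@H]2O[C@@H](C1)[C@@H]1[C@](C)(O)CC[C@@H](C(C)=C)[C@@H]12 | intermediate
26 | C4 alcohol: 25 with free 4-OH (3,4,11-triol) | C/C1=C/C[C@@H](O)[C@](C)(O)[C@H]2O[C@@H](C1)[C@@H]1[C@](C)(O)CC[C@@H](C(C)=C)[C@@H]12 | intermediate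
27 | C4 octanoate: 26 with 4-O-octanoyl | C/C1=C/C[C@@H](OC(=O)CCCCCCC)[C@](C)(O)[C@H]2O[C@@H](C1)[C@@H]1[C@](C)(O)CC[C@@H](C(C)=C)[C@@H]12 | intermediate
28 | alkylborane: 27 with C14 carrying (S)-CH(CH3)CH2–(9-borabicyclo[3.3.1]nonan-9-yl) | C/C1=C/C[C@@H](OC(=O)CCCCCCC)[C@](C)(O)[C@H]2O[C@@H](C1)[C@@H]1[C@](C)(O)CC[C@@H]([C@@H](C)CB3C4CCCC3CCC4)[C@@H]12 | intermediate
29 | C16 primary alcohol: 27 with C14 carrying (R)-CH(CH3)CH2OH | C/C1=C/C[C@@H](OC(=O)CCCCCCC)[C@](C)(O)[C@H]2O[C@@H](C1)[C@@H]1[C@](C)(O)CC[C@@H]([C@@H](C)CO)[C@@H]12 | intermediate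
30 | hydroxy aldehyde: 29 with C16 CHO (in equilibrium with the C3–O lactol) | C/C1=C/C[C@@H](OC(=O)CCCCCCC)[C@](C)(O)[C@H]2O[C@@H](C1)[C@@H]1[C@](C)(O)CC[C@@H]([C@@H](C)C=O)[C@@H]12 | intermediate
31 | seven-ring lactone: 6,7-didehydro-6-deoxy-7,19-dihydro derivative of the target (C6=C7 Z, C7 methyl) | C/C1=C/C[C@@H](OC(=O)CCCCCCC)[C@]2(C)OC(=O)[C@H](C)[C@@H]3CC[C@@](C)(O)[C@H]4[C@H](C1)O[C@H]2[C@@H]34 | intermediate
32 | 6,7-epoxide of 31 (6S,7R; oxygen on the outer face) | C[C@@]15O[C@H]5C[C@@H](OC(=O)CCCCCCC)[C@]2(C)OC(=O)[C@H](C)[C@@H]3CC[C@@](C)(O)[C@H]4[C@H](C1)O[C@H]2[C@@H]34 | intermediate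
33 | target (1S,2S,3S,4R,6S,9S,10R,11R,14R,15R) | C=C1C[C@@H]2O[C@H]3[C@H]4[C@@H](CC[C@@](C)(O)[C@H]42)[C@@H](C)C(=O)O[C@@]3(C)[C@H](OC(=O)CCCCCCC)C[C@@H]1O | target

**Step count and risks**

Total step count: 25 (24 on the main line plus the one-step preparation of phosphonate 15).
Longest linear sequence: 24 steps (1 → 33; steps 1–10 and 12–25).

Three steps most likely to fail:

Step 7 (C9 set by enolate alkylation of a monocyclic dioxanone; the facial bias may be too small). The fallback makes the ether stereocentre by SN2 etherification instead, setting out from 5 and coming back at 10. Commercial methyl (2R)-oxirane-2-carboxylate (L-serine-derived) is opened at its CH2 with isopropenylmagnesium bromide and catalytic CuI to give methyl (2R)-2-hydroxy-4-methylpent-4-enoate F1. Tf2O and 2,6-lutidine convert this into methyl (2R)-4-methyl-2-(trifluoromethylsulfonyloxy)pent-4-enoate F2. The sodium alkoxide of 5 (NaH, THF, −20 °C) displaces the triflate with inversion to give the ether ester F3. Aqueous acetic acid and then PPTS in hot toluene remove the acetonide and close the six-membered lactone to the hydroxy dioxanone F4, and TBSOTf with 2,6-lutidine returns the material to 10.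

Step 16 (thioacetal hydrolysis next to the acid-labile 2-methoxydiene). The fallback changes the order so that the diene is released last, setting out from 17 and coming back at 22. MeMgCl adds to the C3 ketone of 17 to give the carbinol dienyl triflate F5. MeI and CaCO3 in aqueous MeCN unmask the C1 aldehyde on this less sensitive triflyloxy diene to give the aldehyde dienyl triflate F6, and Ph3P=CHC(O)CH3 gives the enone dienyl triflate F7. Formate reduction with Pd(OAc)2, PPh3 and Bu3N then generates the methoxydiene in the presence of the dienophile, and the cycloaddition gives 22.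

Step 24 (the face of epoxidation fixes C6; the regiochemistry of the following opening is a lesser concern). The fallback corrects C6 by oxidation and reduction, setting out from 31 and coming back at 33. If the peracid attacks the other face, the epimeric epoxide F8 forms and the Cp2TiCl step gives the diol F9. Dess–Martin periodinane oxidises this to the exocyclic enone F10, and Luche reduction (NaBH4, CeCl3·7H2O, MeOH, −78 °C) delivers hydride from the same exposed face the peracid used, giving 33.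

**Further compounds**

F1 | step 7 | methyl (2R)-2-hydroxy-4-methylpent-4-enoate | COC(=O)[C@H](O)CC(C)=C
F2 | step 7 | methyl (2R)-4-methyl-2-{[(trifluoromethyl)sulfonyl]oxy}pent-4-enoate | COC(=O)[C@H](OS(=O)(=O)C(F)(F)F)CC(C)=C
F3 | step 7 | ether ester: 5 with the carbinol oxygen bonded to C2 of methyl (2S)-4-methylpent-4-enoate | C=CC[C@H]1OC(C)(C)O[C@H]1[C@@H](O[C@@H](CC(C)=C)C(=O)OC)C2SCCCS2
F4 | step 7 | hydroxy dioxanone: 10 without the silyl group | C=CC[C@@H](O)[C@H]1OC(=O)[C@H](CC(C)=C)O[C@H]1C2SCCCS2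
F5 | step 16 | carbinol dienyl triflate: 17 with C3 as C(CH3)OH | C=C(OS(=O)(=O)C(F)(F)F)/C(OC)=C/[C@@H]1C/C(C)=C\C[C@@H](O[Si](C)(C)C(C)(C)C)[C@](C)(O)[C@@H](O1)C2SCCCS2
F6 | step 16 | aldehyde dienyl triflate: F5 with CHO on C2 | C=C(OS(=O)(=O)C(F)(F)F)/C(OC)=C/[C@@H]1C/C(C)=C\C[C@@H](O[Si](C)(C)C(C)(C)C)[C@](C)(O)[C@@H](O1)C=O
F7 | step 16 | enone dienyl triflate: F6 with (E)-CH=CH–C(O)CH3 on C2 | C=C(OS(=O)(=O)C(F)(F)F)/C(OC)=C/[C@@H]1C/C(C)=C\C[C@@H](O[Si](C)(C)C(C)(C)C)[C@](C)(O)[C@@H](O1)/C=C/C(C)=O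
F8 | step 24 | epimeric (6R,7S) epoxide of 31 | C[C@]15O[C@@H]5C[C@@H](OC(=O)CCCCCCC)[C@]2(C)OC(=O)[C@H](C)[C@@H]3CC[C@@](C)(O)[C@H]4[C@H](C1)O[C@H]2[C@@H]34
F9 | step 24 | diol | C=C1C[C@@H]2O[C@H]3[C@H]4[C@@H](CC[C@@](C)(O)[C@H]42)[C@@H](C)C(=O)O[C@@]3(C)[C@H](OC(=O)CCCCCCC)C[C@H]1O
F10 | step 24 | 6-oxo enone | C=C1C[C@@H]2O[C@H]3[C@H]4[C@@H](CC[C@@](C)(O)[C@H]42)[C@@H](C)C(=O)O[C@@]3(C)[C@H](OC(=O)CCCCCCC)CC1=O
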